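The rate constants are those of an exercise; the rest is arithmetic.

Watch the split.

    starting material + enzyme → target + enzyme, rate k1*[starting material]^1.5*[enzyme]/(1 + ([starting material]/Kh1)^1.5) (Kh1 = 0.10 M, k1 = 1700 L¹·⁵ mol⁻¹·⁵ min⁻¹)
    2 starting material → self-condensation product (k2 = 0.19 L mol⁻¹ min⁻¹)
    solid substrate ⇌ starting material, rate k3*(cs3 - [starting material]) while solid is left; crystals form when [starting material] > cs3 (cs3 = 32 mM, k3 = 0.0045 min⁻¹)

solid substrate 0.12 M; enzyme 12 µM; time 5.0 d

* target at 5.0 d, in percent of the solid substrate charged
* amount of target if the flask were left three thousand times as long, in percent of the solid substrate charged

- percentages count the solid substrate that a species holds: one self-condensation product counts as two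
- for a step with 2 of a species take k times the square, and two of it per event
- solid, in amounts per volume of the solution: solid substrate
- at the start none of the solid substrate is in solution
- run time (flask): 5.0 d

While solid remained, I expected the starting material to hold at a level where dissolving replaced what both paths took, so I solved that balance by hand, first with self-condensation alone and then with both losses:

Level with self-condensation alone: 14.4 mM

Split at that level: 0.424

Level with both losses: 12.7 mM

Split at the corrected level: 0.456

This last figure is the split number (selectivity factor), the rate at which starting material goes to target divided by the rate at which it goes to self-condensation product, at the level held while solid remains; it is less than one, and at that level it would send 31.3% of the dissolved material to target.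

One number was not quite enough, since the split grows as the level falls: I integrated the final pool, 10.6% of the charge, and got a share of 42.9%, higher than the share at the level.

Target: 32.6%

I reckoned that the solid would last about 0.958 d, and the days remaining after that far exceeded the 143 min lifetime of starting material at the level, so I gave this figure for both questions.

The forecast, 33.1% and 33.2%, stood higher than my figure, and it too held that “the leftover pool then drains with somewhat better selectivity”.

The flask gave 32.9% and 33.0%. At 0.445 d in this flask, starting material was made 1.00 times as fast as it was used up, and at 0.500 d target held 14.5% against 30.8% in self-condensation product, a share of 32.0%. For the flask with 3.0 × 10⁻⁶ M of enzyme, I scaled the split with the enzyme while keeping my level, which gave 0.114, a share of 10.2%, and that flask held 10.5% target at 5.00 d.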